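The route rests on closing both the tetrahydropyran and the ten-membered carbocycle of this 4,8-epoxybriarane in one Lewis-acid operation. The C4 hydroxyl adds to C8, the β-carbon of the C19 lactone carbonyl in a 4-formylbutenolide (O–C8 bond); the α-alkoxy aldehyde so formed at C9 is chelated and attacked by C10 of a ring-A allylsilane, whose allyl shift delivers the C11=C20 methylene (C9–C10 bond). The precursor is monocyclic ring A, carrying at C1 the open C2–C7 chain with the C6 chloride and the butenolide; all other stereocentres are set before by reagent- or substrate-controlled additions.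

Key step: step 21

Remark: atom numbers in names follow the briarane skeleton (C1 quaternary carbon of ring A, C2–C9 along the large ring, C10–C14 ring A, C16 and C20 the methylene carbons on C5 and C11, C17–C19 the lactone carbons, C18 its methyl); 1,3-dihydroxyacetone is taken as its commercial dimer.

Step 1
Reactants: 1 1,4-dioxaspiro[4.5]dec-6-en-8-one
Product: 2 7-(hydroxymethyl)-1,4-dioxaspiro[4.5]dec-6-en-8-one
Conditions: aq. HCHO, DMAP (cat.), THF/H2O, rt
Reagents that add atoms: formaldehyde C=O
Why: Morita–Baylis–Hillman hydroxymethylation at the enone α-carbon, which becomes C1 and carries the future C2.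

Step 2
Reactants: 2 7-(hydroxymethyl)-1,4-dioxaspiro[4.5]dec-6-en-8-one
Product: 3 7-[(tert-butyldimethylsilyloxy)methyl]-1,4-dioxaspiro[4.5]dec-6-en-8-one
Conditions: TBSCl, imidazole, DMF, 0 °C to rt
Reagents that add atoms: tert-butyldimethylsilyl chloride CC(C)(C)[Si](C)(C)Cl
Why: Standard silylation of the primary alcohol, needed before the borane reduction and the cuprate step.

Step 3
Reactants: 3 7-[(tert-butyldimethylsilyloxy)methyl]-1,4-dioxaspiro[4.5]dec-6-en-8-one
Product: 4 (8S)-7-[(tert-butyldimethylsilyloxy)methyl]-1,4-dioxaspiro[4.5]dec-6-en-8-ol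
Conditions: (R)-2-methyl-CBS-oxazaborolidine (cat.), BH3·SMe2, THF, −20 °C
Reagents that add atoms: none
Why: Corey–Bakshi–Shibata reduction of an α-substituted cyclohexenone, in which the alkenyl side acts as the large group, should set the C14 carbinol as (S).

Step 4
Reactants: 4 (8S)-7-[(tert-butyldimethylsilyloxy)methyl]-1,4-dioxaspiro[4.5]dec-6-en-8-ol
Product: 5 (8S)-7-[(tert-butyldimethylsilyloxy)methyl]-8-(methoxymethoxy)-1,4-dioxaspiro[4.5]dec-6-ene
Conditions: MOMCl, iPr2NEt, CH2Cl2, 0 °C to rt
Reagents that add atoms: chloromethyl methyl ether COCCl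
Why: Alkylation of the secondary alcohol gives an ether that tolerates the cuprate and organolithium steps and does not leave from the γ-position of the enone.

Step 5
Reactants: 5 (8S)-7-[(tert-butyldimethylsilyloxy)methyl]-8-(methoxymethoxy)-1,4-dioxaspiro[4.5]dec-6-ene
Product: 6 (4S)-3-[(tert-butyldimethylsilyloxy)methyl]-4-(methoxymethoxy)cyclohex-2-en-1-one
Conditions: PPTS, acetone/H2O, rt
Reagents that add atoms: water O
Why: Mild hydrolysis of the allylic dioxolane unveils the transposed enone (C11 carbonyl, C10=C1) while the MOM and silyl ethers should survive.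

Step 6
Reactants: 6 (4S)-3-[(tert-butyldimethylsilyloxy)methyl]-4-(methoxymethoxy)cyclohex-2-en-1-one
Product: 8 (3S,4S)-3-[(tert-butyldimethylsilyloxy)methyl]-4-(methoxymethoxy)-3-methylcyclohex-1-en-1-yl trifluoromethanesulfonate (methyl trans to OMOM), via lithium enolate 7 (not isolated)
Conditions: Me2CuLi (from MeLi, CuI), Et2O, −78 to −30 °C; then N-(5-chloro-2-pyridyl)bis(trifluoromethanesulfonimide), THF, −78 to 0 °C
Reagents that add atoms: lithium dimethylcuprate [Li+].C[Cu-]C; N-(5-chloro-2-pyridyl)bis(trifluoromethanesulfonimide) O=S(=O)(N(c1ccc(Cl)cn1)S(=O)(=O)C(F)(F)F)C(F)(F)F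
Why: Cuprate conjugate addition anti to the γ-alkoxy group sets the C1 quaternary centre (methyl trans to the C14 oxygen), and O-triflation of the regiodefined enolate fixes the C10=C11 double bond.

Step 7
Reactants: 8 the silyl ether triflate
Product: 9 (3S,4S)-3-(hydroxymethyl)-4-(methoxymethoxy)-3-methylcyclohex-1-en-1-yl trifluoromethanesulfonate
Conditions: HF·pyridine, pyridine, THF, 0 °C
Reagents that add atoms: none
Why: Buffered fluoride cleaves the primary silyl ether and should leave the MOM ether and the vinyl triflate untouched.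

Step 8
Reactants: 9 the primary alcohol
Product: 10 (3R,4S)-3-formyl-4-(methoxymethoxy)-3-methylcyclohex-1-en-1-yl trifluoromethanesulfonate (C2 aldehyde)
Conditions: Dess–Martin periodinane, NaHCO3, CH2Cl2, rt
Reagents that add atoms: none
Why: Dess–Martin oxidation gives the non-enolisable neopentyl aldehyde without risk to the C1 centre.

Step 9
Reactants: 10 the C2 aldehyde; 11 allyl methoxymethyl ether
Product: 12 ring-A triflate carrying at C1 the (1R,2R)-1-hydroxy-2-(methoxymethoxy)but-3-enyl chain (C2 hydroxyl and C3 OMOM syn)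
Conditions: 11, s-BuLi, THF, −78 °C; (−)-Ipc2BOMe; BF3·OEt2; then 10, −78 °C to rt; aq. NaOH, H2O2
Reagents that add atoms: none
Why: Brown γ-alkoxyallylboration through a chair Zimmerman–Traxler transition state gives the 2,3-syn pair, and the reagent derived from (+)-α-pinene should add to the Si face of the aldehyde, which is the face needed for C2 and C3.

Step 10
Reactants: 12 the syn homoallylic alcohol
Product: 13 its C2 tert-butyldimethylsilyl ether
Conditions: TBSOTf, 2,6-lutidine, CH2Cl2, 0 °C
Reagents that add atoms: tert-butyldimethylsilyl triflate CC(C)(C)[Si](C)(C)OS(=O)(=O)C(F)(F)F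
Why: The silyl triflate silylates the hindered neopentylic hydroxyl, which must stay masked until the last step.

Step 11
Reactants: 13 the C2 silyl ether
Product: 15 C4 aldehyde (2,3-syn 3-silyloxy-2-(methoxymethoxy)propanal on ring A), via ozonide 14 (not isolated)
Conditions: O3, CH2Cl2, −78 °C; then PPh3, −78 °C to rt
Reagents that add atoms: ozone [O-][O+]=O
Why: Ozonolysis cleaves the terminal vinyl group while the electron-poor enol triflate should survive.

Step 12
Reactants: 15 the C4 aldehyde; 16 2-bromo-3,3-diethoxyprop-1-ene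
Product: 18 C4 triethylsilyl ether bearing the 2-(diethoxymethyl)vinyl group (3,4-anti), via lithium alkoxide 17 (not isolated)
Conditions: 16, t-BuLi, Et2O, −78 °C; then 15, THF, −78 °C; then TESOTf, 2,6-lutidine, −78 to 0 °C
Reagents that add atoms: triethylsilyl triflate CC[Si](CC)(CC)OS(=O)(=O)C(F)(F)F
Why: Addition of the α-lithioacrolein acetal to the α-alkoxy aldehyde under polar Felkin–Anh control (non-chelating lithium in THF, β-silyloxy group) should give the 3,4-anti carbinol, which is silylated in the same flask.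

Step 13
Reactants: 18 the diethyl acetal
Product: 19 enal (C6 aldehyde, C5=C16 methylene, C4 OTES)
Conditions: aq. oxalic acid on SiO2, CH2Cl2, rt
Reagents that add atoms: water O
Why: The allylic acetal hydrolyses under very mild acid, which should spare the secondary triethylsilyl ether.

Step 14
Reactants: 20 1,3-dihydroxyacetone; 21 ethyl 2-(triphenyl-λ5-phosphanylidene)propanoate
Product: 23 4-(hydroxymethyl)-3-methylfuran-2(5H)-one, via hydroxy ester 22 (not isolated)
Conditions: CH2Cl2, reflux
Reagents that add atoms: none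
Why: Wittig olefination of the symmetrical ketone gives an enoate in which one hydroxymethyl group is always cis to the ester, so lactonisation to the butenolide follows without a geometry problem.

Step 15
Reactants: 23 4-(hydroxymethyl)-3-methylfuran-2(5H)-one
Product: 24 3-methyl-2-(triethylsilyloxy)-4-[(triethylsilyloxy)methyl]furan
Conditions: TESOTf (2.2 equiv), Et3N, CH2Cl2, 0 °C
Reagents that add atoms: triethylsilyl triflate CC[Si](CC)(CC)OS(=O)(=O)C(F)(F)F
Why: Silylation of the alcohol and soft enolisation of the butenolide give the 2-silyloxyfuran, whose only free position is the future C7.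

Step 16
Reactants: 19 the enal; 24 the silyloxyfuran
Product: 25 butenolide alcohol (C6 hydroxyl, C7 lactone oxygen; 4,6-anti and 6,7-threo)
Conditions: BF3·OEt2, CH2Cl2, −78 °C; aq. NaHCO3
Reagents that add atoms: none
Why: Vinylogous Mukaiyama aldol addition, for which the open transition state is expected to give the threo C6/C7 pair and the dipole-minimised β-silyloxy aldehyde the 1,3-anti relation to C4.

Step 17
Reactants: 25 the vinyl triflate
Product: 26 allylsilane (C11 bears CH2SiMe3, C10=C11)
Conditions: Me3SiCH2ZnCl (from Me3SiCH2MgCl, ZnCl2), Pd(PPh3)4 (cat.), LiCl, THF, rt to 40 °C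
Reagents that add atoms: (trimethylsilyl)methylzinc chloride C[Si](C)(C)C[Zn]Cl
Why: Negishi coupling of the enol triflate is placed here because the organozinc tolerates the butenolide and the allylic chloride, which would add to zerovalent palladium, is not yet present.

Step 18
Reactants: 26 the C6 alcohol
Product: 27 C6 chloride (6S, 6,7-anti as in the target)
Conditions: PPh3, hexachloroacetone, 2,6-di-tert-butylpyridine, CH2Cl2, −20 to 0 °C
Reagents that add atoms: hexachloroacetone ClC(Cl)(Cl)C(=O)C(Cl)(Cl)Cl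
Why: Appel-type chlorination through the alkoxyphosphonium chloride should proceed by SN2 with inversion at C6, conditions of this kind being known to convert secondary allylic alcohols without allylic transposition.

Step 19
Reactants: 27 the bis(triethylsilyl) ether
Product: 28 diol (free C4 and C9 hydroxyls)
Conditions: PPTS, MeOH/CH2Cl2, 0 °C to rt
Reagents that add atoms: none
Why: Mild acidic methanolysis removes both triethylsilyl ethers and should leave the neopentylic tert-butyldimethylsilyl ether, the MOM ethers and the allylsilane intact.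

Step 20
Reactants: 28 the diol
Product: 29 hydroxy aldehyde (4-formylbutenolide with free C4 hydroxyl)
Conditions: TEMPO (cat.), PhI(OAc)2, CH2Cl2, rt; used at once
Reagents that add atoms: none
Why: The oxoammonium oxidation is selective for the primary allylic alcohol over the secondary C4 hydroxyl.

Step 21
Reactants: 29 the hydroxy aldehyde
Product: 31 tricyclic C9 alcohol (4,8-ether bridge, ten-membered ring, C11=C20 methylene), via pyranyl aldehyde 30 (not isolated)
Conditions: SnCl4 (2.5 equiv), 2,6-di-tert-butyl-4-methylpyridine, CH2Cl2, 0.002 M, slow addition of 29, −78 to −40 °C; aq. NaHCO3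
Reagents that add atoms: none
Why: SnCl4 turns the C4 hydroxyl into a tin alkoxide and activates the butenolide, so a 6-exo-trig oxa-Michael addition at C8 closes the tetrahydropyran (O–C8 bond) and the enolate is protonated at C17 from the convex face. The α-alkoxy aldehyde so unveiled forms a five-membered tin chelate between the ring oxygen and O9, and C10 of the allylsilane adds to C9 in a Hosomi–Sakurai reaction that closes the ten-membered carbocycle (the eight-membered oxocane of the bridged system) and shifts the double bond to C11=C20. The closest known reaction types are acid-mediated intramolecular oxa-Michael additions to butenolides and chelation-controlled allylsilane additions to α-alkoxy aldehydes, including Lewis-acid-mediated eight- to ten-membered carbocyclisations. C8 is set by C7 because only the cis-fused lactone–pyran can form, C9 by the chelate (attack on the exo face, anti to C7), and C10 by ring A, where the axial C14 OMOM group shields the lower face so that C9 enters cis to the C1 methyl. The step needs attack at C8 and not at C17 in the oxa-Michael addition, which the six- against seven-membered closure and the reversibility of the addition before an irreversible allylation should secure, and it needs cyclisation over oligomerisation, which high dilution secures.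

Step 22
Reactants: 31 the bis(MOM) ether
Product: 32 triol (free C3, C9 and C14 hydroxyls, C2 silyl ether)
Conditions: Me2BBr, CH2Cl2, −78 °C; then aq. NaHCO3/THF
Reagents that add atoms: none
Why: The bromoborane cleaves acetal-type ethers at low temperature and should leave the silyl ether, the lactone, the allylic chloride and both methylene groups alone.

Step 23
Reactants: 32 the triol
Product: 33 3,9,14-triacetate C2 silyl ether
Conditions: Ac2O, DMAP, pyridine, rt
Reagents that add atoms: acetic anhydride CC(=O)OC(C)=O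
Why: DMAP-catalysed acylation esterifies the three free secondary hydroxyls while C2 is still silylated, which fixes the acetylation pattern.

Step 24
Reactants: 33 the triacetate silyl ether
Product: 34 (1S,2R,3S,4R,6S,7R,8R,9S,10S,14S,17R)-3,9,14-triacetoxy-6-chloro-4,8-epoxy-2-hydroxybriara-5(16),11(20)-dien-19,7-olide
Conditions: aq. HF, MeCN, 0 °C to rt
Reagents that add atoms: none
Why: Acidic fluoride removes the last silyl ether under conditions where acetate migration from C3 to C2 is not expected.

Compound list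
1 | 1,4-dioxaspiro[4.5]dec-6-en-8-one | O=C1C=CC2(CC1)OCCO2 | starting material
2 | 7-(hydroxymethyl)-1,4-dioxaspiro[4.5]dec-6-en-8-one | O=C1C(CO)=CC2(CC1)OCCO2 | intermediate
3 | 7-[(tert-butyldimethylsilyloxy)methyl]-1,4-dioxaspiro[4.5]dec-6-en-8-one | O=C1C(CO[Si](C)(C)C(C)(C)C)=CC2(CC1)OCCO2 | intermediate
4 | (8S)-7-[(tert-butyldimethylsilyloxy)methyl]-1,4-dioxaspiro[4.5]dec-6-en-8-ol | O[C@H]1CCC2(OCCO2)C=C1CO[Si](C)(C)C(C)(C)C | intermediate
5 | (8S)-7-[(tert-butyldimethylsilyloxy)methyl]-8-(methoxymethoxy)-1,4-dioxaspiro[4.5]dec-6-ene | COCO[C@H]1CCC2(OCCO2)C=C1CO[Si](C)(C)C(C)(C)C | intermediate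
6 | (4S)-3-[(tert-butyldimethylsilyloxy)methyl]-4-(methoxymethoxy)cyclohex-2-en-1-one | COCO[C@H]1CCC(=O)C=C1CO[Si](C)(C)C(C)(C)C | intermediate
7 | lithium enolate of the 3-methyl ketone (methyl trans to OMOM) | [Li]OC1=C[C@@](C)(CO[Si](C)(C)C(C)(C)C)[C@@H](OCOC)CC1 | intermediate
8 | (3S,4S)-3-[(tert-butyldimethylsilyloxy)methyl]-4-(methoxymethoxy)-3-methylcyclohex-1-en-1-yl trifluoromethanesulfonate | FC(F)(F)S(=O)(=O)OC1=C[C@@](C)(CO[Si](C)(C)C(C)(C)C)[C@@H](OCOC)CC1 | intermediate
9 | (3S,4S)-3-(hydroxymethyl)-4-(methoxymethoxy)-3-methylcyclohex-1-en-1-yl trifluoromethanesulfonate | FC(F)(F)S(=O)(=O)OC1=C[C@@](C)(CO)[C@@H](OCOC)CC1 | intermediate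
10 | (3R,4S)-3-formyl-4-(methoxymethoxy)-3-methylcyclohex-1-en-1-yl trifluoromethanesulfonate | FC(F)(F)S(=O)(=O)OC1=C[C@@](C)(C=O)[C@@H](OCOC)CC1 | intermediate
11 | allyl methoxymethyl ether | C=CCOCOC | starting material
12 | ring-A triflate with (1R,2R)-1-hydroxy-2-(methoxymethoxy)but-3-enyl chain at C1 (2,3-syn) | FC(F)(F)S(=O)(=O)OC1=C[C@@](C)([C@@H](O)[C@H](OCOC)C=C)[C@@H](OCOC)CC1 | intermediate
13 | C2 tert-butyldimethylsilyl ether of 12 | FC(F)(F)S(=O)(=O)OC1=C[C@@](C)([C@@H](O[Si](C)(C)C(C)(C)C)[C@H](OCOC)C=C)[C@@H](OCOC)CC1 | intermediate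
14 | ozonide (1,2,4-trioxolane) of 13 | FC(F)(F)S(=O)(=O)OC1=C[C@@](C)([C@@H](O[Si](C)(C)C(C)(C)C)[C@H](OCOC)C2OCOO2)[C@@H](OCOC)CC1 | intermediate
15 | C4 aldehyde (C2 OTBS and C3 OMOM syn) | FC(F)(F)S(=O)(=O)OC1=C[C@@](C)([C@@H](O[Si](C)(C)C(C)(C)C)[C@H](OCOC)C=O)[C@@H](OCOC)CC1 | intermediate
16 | 2-bromo-3,3-diethoxyprop-1-ene | C=C(Br)C(OCC)OCC | starting material
17 | lithium C4 alkoxide of the acrolein acetal adduct (3,4-anti) | FC(F)(F)S(=O)(=O)OC1=C[C@@](C)([C@@H](O[Si](C)(C)C(C)(C)C)[C@H](OCOC)[C@H](O[Li])C(=C)C(OCC)OCC)[C@@H](OCOC)CC1 | intermediate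
18 | C4 triethylsilyl ether diethyl acetal (3,4-anti) | FC(F)(F)S(=O)(=O)OC1=C[C@@](C)([C@@H](O[Si](C)(C)C(C)(C)C)[C@H](OCOC)[C@H](O[Si](CC)(CC)CC)C(=C)C(OCC)OCC)[C@@H](OCOC)CC1 | intermediate
19 | enal (C6 aldehyde on the C5 methylene carbon) | FC(F)(F)S(=O)(=O)OC1=C[C@@](C)([C@@H](O[Si](C)(C)C(C)(C)C)[C@H](OCOC)[C@H](O[Si](CC)(CC)CC)C(=C)C=O)[C@@H](OCOC)CC1 | intermediate
20 | 1,3-dihydroxyacetone | O=C(CO)CO | starting material
21 | ethyl 2-(triphenyl-λ5-phosphanylidene)propanoate | CCOC(=O)C(C)=P(c1ccccc1)(c1ccccc1)c1ccccc1 | starting material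
22 | ethyl 4-hydroxy-3-(hydroxymethyl)-2-methylbut-2-enoate | CCOC(=O)C(C)=C(CO)CO | intermediate
23 | 4-(hydroxymethyl)-3-methylfuran-2(5H)-one | CC1=C(CO)COC1=O | intermediate
24 | 3-methyl-2-(triethylsilyloxy)-4-[(triethylsilyloxy)methyl]furan | Cc1c(O[Si](CC)(CC)CC)occ1CO[Si](CC)(CC)CC | intermediate
25 | butenolide alcohol, vinyl triflate (6-hydroxyl, 4,6-anti, 6,7-threo) | FC(F)(F)S(=O)(=O)OC1=C[C@@](C)([C@@H](O[Si](C)(C)C(C)(C)C)[C@H](OCOC)[C@H](O[Si](CC)(CC)CC)C(=C)[C@@H](O)[C@@H]2OC(=O)C(C)=C2CO[Si](CC)(CC)CC)[C@@H](OCOC)CC1 | intermediate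
26 | butenolide alcohol, allylsilane | C[Si](C)(C)CC1=C[C@@](C)([C@@H](O[Si](C)(C)C(C)(C)C)[C@H](OCOC)[C@H](O[Si](CC)(CC)CC)C(=C)[C@@H](O)[C@@H]2OC(=O)C(C)=C2CO[Si](CC)(CC)CC)[C@@H](OCOC)CC1 | intermediate
27 | C6 chloride (6S,7R), bis(triethylsilyl) ether | C[Si](C)(C)CC1=C[C@@](C)([C@@H](O[Si](C)(C)C(C)(C)C)[C@H](OCOC)[C@H](O[Si](CC)(CC)CC)C(=C)[C@H](Cl)[C@@H]2OC(=O)C(C)=C2CO[Si](CC)(CC)CC)[C@@H](OCOC)CC1 | intermediate
28 | chloro diol (free C4 and C9 hydroxyls) | C[Si](C)(C)CC1=C[C@@](C)([C@@H](O[Si](C)(C)C(C)(C)C)[C@H](OCOC)[C@H](O)C(=C)[C@H](Cl)[C@@H]2OC(=O)C(C)=C2CO)[C@@H](OCOC)CC1 | intermediate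
29 | hydroxy aldehyde (4-formylbutenolide, free C4 hydroxyl) | C[Si](C)(C)CC1=C[C@@](C)([C@@H](O[Si](C)(C)C(C)(C)C)[C@H](OCOC)[C@H](O)C(=C)[C@H](Cl)[C@@H]2OC(=O)C(C)=C2C=O)[C@@H](OCOC)CC1 | intermediate
30 | pyranyl lactone aldehyde (O–C8 bond formed, C8 S, C17 R) | O=C[C@@]12O[C@H](C(=C)[C@H](Cl)[C@@H]1OC(=O)[C@@H]2C)[C@@H](OCOC)[C@H](O[Si](C)(C)C(C)(C)C)[C@]3(C)C=C(C[Si](C)(C)C)CC[C@@H]3OCOC | intermediate
31 | tricyclic C9 alcohol, 3,14-bis(MOM) ether, 2-silyl ether (stereocentres as in 34) | C=C1CC[C@H](OCOC)[C@@]2(C)[C@H]1[C@H](O)[C@@]13O[C@H](C(=C)[C@H](Cl)[C@@H]1OC(=O)[C@@H]3C)[C@@H](OCOC)[C@@H]2O[Si](C)(C)C(C)(C)C | intermediate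
32 | 3,9,14-triol 2-silyl ether | C=C1CC[C@H](O)[C@@]2(C)[C@H]1[C@H](O)[C@@]13O[C@H](C(=C)[C@H](Cl)[C@@H]1OC(=O)[C@@H]3C)[C@@H](O)[C@@H]2O[Si](C)(C)C(C)(C)C | intermediate
33 | 3,9,14-triacetate 2-silyl ether | C=C1CC[C@H](OC(C)=O)[C@@]2(C)[C@H]1[C@H](OC(C)=O)[C@@]13O[C@H](C(=C)[C@H](Cl)[C@@H]1OC(=O)[C@@H]3C)[C@@H](OC(C)=O)[C@@H]2O[Si](C)(C)C(C)(C)C | intermediate
34 | (1S,2R,3S,4R,6S,7R,8R,9S,10S,14S,17R)-3,9,14-triacetoxy-6-chloro-4,8-epoxy-2-hydroxybriara-5(16),11(20)-dien-19,7-olide | C=C1CC[C@H](OC(C)=O)[C@@]2(C)[C@H]1[C@H](OC(C)=O)[C@@]13O[C@H](C(=C)[C@H](Cl)[C@@H]1OC(=O)[C@@H]3C)[C@@H](OC(C)=O)[C@@H]2O | target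

Total step count: 24. Longest linear sequence: 22 steps (steps 1–13 and 16–24); steps 14 and 15 make the furan in a side branch.

Steps most likely to fail

Step 21. The oxa-Michael addition may take the wrong course (attack at C17 under activation by the aldehyde, or ionisation of the C4/C9 lactol and allylation at C9 to an oxepane), the allylsilane may add to the wrong face of C9 or C10, or the medium ring may not close. The fallback separates the two ring closures and changes their oxidation level. From diol 28, a Sc(OTf)3-catalysed 6-exo oxa-Michael addition is run while C9 is still an alcohol, so that only the lactone carbonyl activates and C8 is the only β-carbon; this should give the pyranyl lactone alcohol F1. Dess–Martin oxidation of F1 gives the aldehyde 30 as an isolated compound, and a separate chelation-controlled Hosomi–Sakurai cyclisation (MgBr2·OEt2 or SnCl4, CH2Cl2, high dilution) returns to the route at 31.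

Step 16. The 1,3-induction from C4 may give poor facial selectivity at C6, or the threo preference at C6/C7 may erode. The fallback replaces substrate control in an open transition state by catalyst control with a different nucleophile. Butenolide 23 is silylated on oxygen only (TESCl, imidazole) to the silyl ether butenolide F2, and F2 is added to enal 19 in a direct vinylogous aldol reaction under soft enolisation with a chiral bifunctional guanidine or amine–thiourea base, returning to the route at 25.

Step 18. The alkoxyphosphonium ion may collapse with allylic transposition to the C16 chloride or by elimination instead of SN2 inversion at the hindered C6. The fallback uses a discrete sulfonate displacement: alcohol 26 is converted with ClCH2SO2Cl and pyridine into the C6 chloromethanesulfonate F3, which is displaced with LiCl in DMF with inversion, returning to the route at 27.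

Further compounds
F1 | step 21 | pyranyl lactone C9 alcohol (O–C8 bond formed, allylsilane intact) | OC[C@@]12O[C@H](C(=C)[C@H](Cl)[C@@H]1OC(=O)[C@@H]2C)[C@@H](OCOC)[C@H](O[Si](C)(C)C(C)(C)C)[C@]3(C)C=C(C[Si](C)(C)C)CC[C@@H]3OCOC
F2 | step 16 | 3-methyl-4-[(triethylsilyloxy)methyl]furan-2(5H)-one | CC1=C(CO[Si](CC)(CC)CC)COC1=O
F3 | step 18 | C6 chloromethanesulfonate of 26 | C[Si](C)(C)CC1=C[C@@](C)([C@@H](O[Si](C)(C)C(C)(C)C)[C@H](OCOC)[C@H](O[Si](CC)(CC)CC)C(=C)[C@@H](OS(=O)(=O)CCl)[C@@H]2OC(=O)C(C)=C2CO[Si](CC)(CC)CC)[C@@H](OCOC)CC1
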